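| setting | south | north-east | flask |
|---|---|---|---|
| D | 0.40 M | 0.40 M | 0.40 M |
| G | 0.40 M | 0.40 M | 0.40 M |
| L | 0.48 M | 0.96 M | 0.480 M |
| Q | 0.20 M | 0.20 M | 0.200 M |
| temperature | 25 °C | 20 °C | 25 °C |
| remark | the very flask that is asked about, followed so far | run made earlier |  |
| time |  |  | 20 h |

south run (percent of the D and G together charged): time / h: Z / % = 1.50: 33.6; 3.00: 34.5; 6.00: 34.5; 10.0: 31.5; 20.0: 33.5

north-east run (percent of the D and G together charged): time / min: Z / % = 5.00: 14.1; 10.0: 25.6; 15.0: 29.5; 30.0: 38.8; 60.0: 46.8

(scatter of a reading: 1 percentage point)

- amber: at 20 h raise the temperature by 20 K, then wait 20 h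
- green: at 20 h take out 90% of the Z then present, then wait 20 h
- teal: change nothing and wait 20 h more
- grey: at 20 h add L, 100% of the amount charged, then wait 20 h

- L is single-handed; D and G are mirror images of each other, charged as a racemate, each of them at the stated concentration
- Z that was removed still counts
- steps thought possible: L + D -> Z; L + G -> J; L + Q -> E
- additions bring no volume worth counting
- the handed part of L does not stay in what it makes, so the products of the two hands are mirror images too

1. Z, in percent of the D and G together first charged, at 20 h
2. the option that brings most further Z ("none" if no option brings more than 2 percentage points) (amber / green / teal / grey / none)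
3. Z present, with what was taken out counted in, in percent of the D and G together first charged, after green
4. Z present, with what was taken out counted in, in percent of the D and G together first charged, after grey

- The small charge of Q, 0.200 M, was where I began, since it stands beside 0.480 M of L in the south flask, and I had to decide at 20 h whether to leave that flask, heat it, draw off Z or add L.
- Each step uses one L, and I counted one L for each Q. For the south flask I reckoned 35.0%: this is spare L, the charge of L less the charge of Q, in percent of the D and G together charged.
- Spare L came from the charges, so the readings could test it. Z in the south run stayed level, with 33.6% at 1.50 h and 33.5% at 20.0 h, and the 5 readings average 33.5%, each with a scatter of 1 percentage point.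
- I treated Z as the large term and J as the correction, so Z is spare L less J. The gap of 1.5 points I booked as J, since Z had stopped rising while D, by that average of readings, stood at 16.5%. So I took L for the limiting reagent in the south flask.
- Z and J are mirror images, so a true equilibrium holds them equal, yet Z stood far above that gap. I therefore expected teal, amber and green to bring no further Z, and Z at 33.5% after green.
- Grey adds L worth 60.0% of the D and G together charged, more than my figure for the D left, so I took the D charge of 50.0% as the limit on Z. Spare L then totals 95.0%, as in the north-east run, where Z reached 46.8% at 60.0 min, up from 38.8% at 30.0 min, at 20 °C. I committed to grey, with Z near 50.0%.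
- The forecast, made from the same runs, called this an “irreversible kinetic resolution” and gave 33.5% now, grey as best, 33.5% after green and 49.5% after grey, a little below my figure for grey.
- The flask gave 34.1% now, grey as best with a gain of 16 points, 34.1% after green and 50.0% after grey.

    L + D → Z (k = 0.169 /M/min, Ea = 71.0 kJ/mol)
    L + G → J (k = 0.00262 /M/min, Ea = 68.0 kJ/mol)
    L + Q → E (k = 5.42 /M/min, Ea = 45.0 kJ/mol)
    (constants at 25 °C)

- Spare L less Z in this flask is 0.90 points, and J stood at 0.881% after 20.0 h. The forecast's 33.5% was made for 0.200 M of Q, and a run with less Q shows what would make it wrong. With cQ at 0.080 M and the other charges unchanged, spare L is 50.0%. J took 2.32% of that by 20.0 h, and Z stood at 47.7%.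

The runs stem from a simulated flask for an exercise; noise was put on by code.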